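**Strategy.** Everything rests on disconnecting the two secondary benzoate C–O bonds, C3–O and C6–O, of the cyclohexene ring at once. The key step exploits the C3(OBz)–C4=C5–C6(OBz) unit, whose benzoates lie trans across the ring alkene: a chloride-free Pd(OAc)2/benzoquinone 1,4-dibenzoyloxylation of a C3=C4–C5=C6 diene forms both bonds, sets C3 and C6, and leaves C4=C5. The precursor is the (1R,2R)-cyclohexa-3,5-diene-1,2-diol acetonide that already holds the quaternary C1 carbinol, the C2 oxygen and the C7 benzoate. It comes from 4-hydroxybenzyl alcohol by oxidative dearomatisation and an enantioselective oxa-Michael desymmetrisation of the resulting p-quinol.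

Key step: step 6

Remarks on the chemistry:
- Numbering: ring carbons C1 (quaternary carbinol), C2 (secondary carbinol), C3 to C6, exocyclic C7. With the ring drawn flat, the C1 and C2 oxygens and the C3 benzoate sit on one face; the C6 benzoate and C7 sit on the other. The target is (1R,2R,3R,6R).
- With CH2OBz on C1 the diene acetonide is (1R,2R), because C2 outranks C7 at C1; the same spatial arrangement in the corresponding 1-carboxylic acid is (1S,2R).
- Assumption: the quinine-derived thiourea is taken to give the (1R,2R) adduct in step 3. The sense of induction is inferred by analogy; the quinidine-derived pseudoenantiomer would be used if it proves opposite.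

**Step 1**
Reactants: 1 4-hydroxybenzyl alcohol; 2 benzoic acid
Product: 3 4-hydroxybenzyl benzoate
Conditions: PPh3, DIAD, THF, 0 °C to 25 °C
Reagents that add atoms: benzoic acid (compound 2), OC(=O)c1ccccc1
Why: Mitsunobu esterification: only benzoic acid is acidic enough to protonate the PPh3/DIAD betaine, so its carboxylate should displace the activated primary benzylic oxygen while the much less acidic phenol stays free; no stereocentre is formed.

**Step 2**
Reactants: 3 4-hydroxybenzyl benzoate
Product: 4 (1-hydroxy-4-oxocyclohexa-2,5-dien-1-yl)methyl benzoate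
Conditions: PhI(OAc)2, MeCN/H2O (3:1), 0 °C
Reagents that add atoms: water, O
Why: Hypervalent-iodine oxidative dearomatisation of a para-substituted phenol: PhI(OAc)2 activates the phenol oxygen and water adds at the para carbon to give the achiral p-quinol, the C7 ester blocking retro-aldol loss of formaldehyde.

**Step 3**
Reactants: 4 (1-hydroxy-4-oxocyclohexa-2,5-dien-1-yl)methyl benzoate; 5 phenylboronic acid
Product: 8 acetonide of (4R,5R)-4-(benzoyloxymethyl)-4,5-dihydroxycyclohex-2-en-1-one, via cyclic phenylboronate 6 (not isolated), via free diol 7 (not isolated)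
Conditions: PhB(OH)2, 1-[3,5-bis(trifluoromethyl)phenyl]-3-[(8S,9S)-6'-methoxycinchonan-9-yl]thiourea (15 mol %), 4 Å molecular sieves, toluene, 25 °C; then pinacol, Me2C(OMe)2, TsOH·H2O (cat.), acetone, 25 °C
Reagents that add atoms: phenylboronic acid (compound 5), OB(O)c1ccccc1; 2,2-dimethoxypropane, COC(C)(C)OC
Why: Amine–thiourea-catalysed boronic acid hemiester oxa-Michael addition to a γ-hydroxy enone: the C1 hydroxyl binds PhB(OH)2, the amine-activated B–OH adds to one of the two enantiotopic β-carbons while the thiourea holds the carbonyl, so the five-membered boronate forces C2–O cis to C1–O and the catalyst selects the arm that makes C1 and C2 both R; pinacol then takes the boron and the diol is ketalised by acid-catalysed transacetalisation before retro-Michael loss can occur.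

**Step 4**
Reactants: 8 acetonide of (4R,5R)-4-(benzoyloxymethyl)-4,5-dihydroxycyclohex-2-en-1-one
Product: 10 (1R,2R)-1-(benzoyloxymethyl)-4-(trifluoromethanesulfonyloxy)cyclohexa-3,5-diene-1,2-diol acetonide, via lithium dienolate 9 (not isolated)
Conditions: LiN(SiMe3)2, THF, –78 °C; then N-(5-chloropyridin-2-yl)bis(trifluoromethanesulfonimide), –78 to –40 °C
Reagents that add atoms: N-(5-chloropyridin-2-yl)bis(trifluoromethanesulfonimide), O=S(=O)(N(c1ccc(Cl)cn1)S(=O)(=O)C(F)(F)F)C(F)(F)F
Why: Kinetic enolisation and O-sulfonylation (enol triflate formation): C3 is the only enolisable position, and the lithium counter-ion at –78 °C should hold back E1cB loss of the C2 oxygen; C1 and C2 are untouched.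

**Step 5**
Reactants: 10 (1R,2R)-1-(benzoyloxymethyl)-4-(trifluoromethanesulfonyloxy)cyclohexa-3,5-diene-1,2-diol acetonide
Product: 11 (1R,2R)-1-(benzoyloxymethyl)cyclohexa-3,5-diene-1,2-diol acetonide
Conditions: Pd(OAc)2 (5 mol %), PPh3 (10 mol %), HCO2H, Bu3N, DMF, 50 °C
Reagents that add atoms: none
Why: Pd(OAc)2/PPh3-catalysed formate reduction of a vinyl triflate (oxidative addition, formate exchange, decarboxylation, C–H reductive elimination) should replace C4–OTf by C4–H without moving the diene or touching C1 and C2.

**Step 6**
Reactants: 11 (1R,2R)-1-(benzoyloxymethyl)cyclohexa-3,5-diene-1,2-diol acetonide; 2 benzoic acid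
Product: 12 (1S,2R,3R,6R)-3,6-bis(benzoyloxy)-1-(benzoyloxymethyl)cyclohex-4-ene-1,2-diol acetonide
Conditions: Pd(OAc)2 (5 mol %, pre-stirred with PhCO2H), p-benzoquinone (20 mol %), MnO2 (1.5 equiv), PhCO2Li, PhCO2H, acetone, 25 °C, no chloride, slow addition of 11
Reagents that add atoms: benzoic acid (compound 2), OC(=O)c1ccccc1; lithium benzoate, [Li+].[O-]C(=O)c1ccccc1
Why: Pd(O2CPh)2 formed in situ should bind the C3=C4–C5=C6 diene on the face anti to the dioxolane; benzoate from solution then attacks C3 anti to the metal (trans-acyloxypalladation) to give a π-allylpalladium intermediate over C4–C6, benzoquinone coordination induces migration of a metal-bound benzoate to C6 on the metal's own face, and the zerovalent palladium released is returned to the divalent state by benzoquinone, itself recycled by MnO2. The closest known reaction is the chloride-free Pd(OAc)2/benzoquinone trans-1,4-diacyloxylation of cyclohexa-1,3-dienes with carboxylic acids in acetone; no ring is closed. C3 (R) is set by the external anti attack, which places its benzoate cis to the C2 oxygen, and C6 (R) by the syn delivery from the metal, which places its benzoate trans to the C3 benzoate and to the C1 oxygen; both follow from the face the metal occupies, which the cis-fused acetonide fixes. The step needs first attack at C3 and not C6 (C6 is neopentylic beside the quaternary C1, whereas C3 adjoins only the methine C2), 1,4- over 1,2-addition (the allyl terminus next to the new electron-poor C3–O carbon is deactivated), and trans over cis addition (chloride, which would displace benzoate from the metal, is excluded). Catalytic quinone and slow diene addition should keep Diels–Alder capture of the diene low, and pre-exchange of the acetate ligands avoids mixed acetate esters.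

**Step 7**
Reactants: 12 (1S,2R,3R,6R)-3,6-bis(benzoyloxy)-1-(benzoyloxymethyl)cyclohex-4-ene-1,2-diol acetonide
Product: 13 (1R,2R,3R,6R)-3,6-bis(benzoyloxy)-1-(benzoyloxymethyl)cyclohex-4-ene-1,2-diol
Conditions: CF3CO2H/H2O (9:1), CH2Cl2, 0 °C
Reagents that add atoms: none
Why: Acid-catalysed hydrolysis of the isopropylidene acetal: cleavage occurs at the acetal carbon, so the C1–O and C2–O bonds and all four stereocentres are untouched, and cold aqueous CF3CO2H should spare the benzoates, whose allylic ionisation at C3 and C6 is disfavoured by the neighbouring oxygens.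

**Compound list**
1 | 4-hydroxybenzyl alcohol | OCc1ccc(O)cc1 | starting material
2 | benzoic acid | OC(=O)c1ccccc1 | starting material
3 | 4-hydroxybenzyl benzoate | O=C(OCc1ccc(O)cc1)c1ccccc1 | intermediate
4 | (1-hydroxy-4-oxocyclohexa-2,5-dien-1-yl)methyl benzoate (achiral p-quinol) | O=C(OCC1(O)C=CC(=O)C=C1)c1ccccc1 | intermediate
5 | phenylboronic acid | OB(O)c1ccccc1 | starting material
6 | cis-fused B-phenyl dioxaborolane across the C1 and C2 oxygens of 7, (1R,2R) | O=C(OC[C@@]1(OB(c3ccccc3)O2)[C@H]2CC(=O)C=C1)c1ccccc1 | intermediate (not isolated)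
7 | (4R,5R)-4-(benzoyloxymethyl)-4,5-dihydroxycyclohex-2-en-1-one (cis-diol) | O=C(OC[C@@]1(O)[C@H](O)CC(=O)C=C1)c1ccccc1 | intermediate (not isolated)
8 | acetonide of (4R,5R)-4-(benzoyloxymethyl)-4,5-dihydroxycyclohex-2-en-1-one | O=C(OC[C@@]1(OC(C)(C)O2)[C@H]2CC(=O)C=C1)c1ccccc1 | intermediate
9 | lithium C3=C4 dienolate of 8 | O=C(OC[C@@]1(OC(C)(C)O2)[C@H]2C=C([O-])C=C1)c1ccccc1.[Li+] | intermediate (not isolated)
10 | (1R,2R)-1-(benzoyloxymethyl)-4-(trifluoromethanesulfonyloxy)cyclohexa-3,5-diene-1,2-diol acetonide | O=C(OC[C@@]1(OC(C)(C)O2)[C@H]2C=C(OS(=O)(=O)C(F)(F)F)C=C1)c1ccccc1 | intermediate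
11 | (1R,2R)-1-(benzoyloxymethyl)cyclohexa-3,5-diene-1,2-diol acetonide | O=C(OC[C@@]1(OC(C)(C)O2)[C@H]2C=CC=C1)c1ccccc1 | intermediate
12 | (1S,2R,3R,6R)-3,6-bis(benzoyloxy)-1-(benzoyloxymethyl)cyclohex-4-ene-1,2-diol acetonide (same spatial arrangement as 13; the C1 descriptor changes by CIP ranking only) | O=C(OC[C@@]1(OC(C)(C)O2)[C@H]2[C@H](OC(=O)c2ccccc2)C=C[C@H]1OC(=O)c1ccccc1)c1ccccc1 | intermediate
13 | (1R,2R,3R,6R)-3,6-bis(benzoyloxy)-1-(benzoyloxymethyl)cyclohex-4-ene-1,2-diol | O=C(OC[C@@]1(O)[C@H](O)[C@H](OC(=O)c2ccccc2)C=C[C@H]1OC(=O)c1ccccc1)c1ccccc1 | target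

**Totals.** Total step count: 7. Longest linear sequence: 7 steps (1 to 13).

**Steps most likely to fail**

Step 6. The metal may bind the wrong diene face, the first attack may go to C6, 1,2-addition may compete, the diene may be lost by cycloaddition to the quinone, or zerovalent palladium may ionise the allylic benzoates and erode the trans geometry. The fallback makes both C–O bonds by oxygen cycloaddition and sets out from diene 11. Tetraphenylporphyrin-sensitised photooxygenation (O2, hν, CH2Cl2, –40 °C) should add singlet oxygen across C3 and C6 on the face anti to the dioxolane, giving the C3,C6-endoperoxide F1. Thiourea in MeOH cleaves the O–O bond to the 3,6-cis-enediol F2, with both hydroxyls anti to the acetonide. A Mitsunobu reaction with benzoic acid 2 (PPh3, DIAD, THF, 0 °C) should engage only the C3 hydroxyl, since the C6 hydroxyl is neopentylic, and invert it to the C3 benzoate F3, now syn to the C2 oxygen. Benzoylation of the remaining C6 hydroxyl (PhCOCl, pyridine, DMAP) comes back to the route at acetonide 12.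

Step 4. The enolate may expel the C2 acetonide oxygen (E1cB) faster than it is sulfonylated, which would destroy both stereocentres. The fallback avoids any enolate and sets out from enone 8. Luche reduction (NaBH4, CeCl3·7H2O, MeOH, –78 °C) gives the allylic alcohol F4; either C4 epimer serves. Methyl chloroformate and pyridine give the allylic methyl carbonate F5. Pd(PPh3)4 (5 mol %) in dioxane at 80 °C should ionise the carbonate to a π-allyl complex over C4–C6, and β-hydride loss from C3 (C1 carries no hydrogen) gives the diene. This comes back to the route at diene 11 and replaces steps 4 and 5.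

Step 3. Hemiester formation at the hindered tertiary carbinol may be slow, discrimination between the two enone arms may be poor, or the adduct may revert by retro-Michael reaction. The fallback takes both stereocentres from a biocatalytic arene dihydroxylation and sets out from benzoic acid 2. Whole cells of Ralstonia eutropha B9 (benzoate dioxygenase, no diol dehydrogenase) oxidise it to (1S,2R)-1,2-dihydroxycyclohexa-3,5-diene-1-carboxylic acid F6. 2,2-Dimethoxypropane and TsOH·H2O in acetone give the acetonide acid F7, and LiAlH4 (THF, 0 °C) gives the primary alcohol F8. PhCOCl and pyridine then benzoylate C7. This comes back to the route at diene 11 and bypasses steps 1 to 5.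

**Further compounds**
F1 | step 6 | C3,C6-endoperoxide of 11, peroxide bridge anti to the dioxolane | O=C(OC[C@@]1(OC(C)(C)O2)[C@H]2[C@@H]3C=C[C@H]1OO3)c1ccccc1
F2 | step 6 | 1-(benzoyloxymethyl)cyclohex-4-ene-1,2,3,6-tetrol 1,2-acetonide, C3 and C6 hydroxyls cis to each other and anti to the dioxolane | O=C(OC[C@@]1(OC(C)(C)O2)[C@H]2[C@@H](O)C=C[C@H]1O)c1ccccc1
F3 | step 6 | C3 benzoate (syn to the C2 oxygen) of the 1,2-acetonide with free C6 hydroxyl | O=C(OC[C@@]1(OC(C)(C)O2)[C@H]2[C@H](OC(=O)c3ccccc3)C=C[C@H]1O)c1ccccc1
F4 | step 4 | allylic C4 alcohol from 8, either C4 epimer | O=C(OC[C@@]1(OC(C)(C)O2)[C@H]2CC(O)C=C1)c1ccccc1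
F5 | step 4 | allylic C4 methyl carbonate of F4 | O=C(OC[C@@]1(OC(C)(C)O2)[C@H]2CC(OC(=O)OC)C=C1)c1ccccc1
F6 | step 3 | (1S,2R)-1,2-dihydroxycyclohexa-3,5-diene-1-carboxylic acid | OC(=O)[C@@]1(O)[C@H](O)C=CC=C1
F7 | step 3 | acetonide of F6 | OC(=O)[C@@]1(OC(C)(C)O2)[C@H]2C=CC=C1
F8 | step 3 | (1R,2R)-1-(hydroxymethyl)cyclohexa-3,5-diene-1,2-diol acetonide | OC[C@@]1(OC(C)(C)O2)[C@H]2C=CC=C1
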